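A direct plan would C-prenylate 2,4,6-trihydroxyacetophenone and 4-hydroxybenzaldehyde to the prenyl ketone A1 and the prenyl aldehyde A2, would condense these to the 2',4',6'-trihydroxychalcone A3, and would close ring C by an enantioselective intramolecular oxa-Michael addition. Its weakest steps would be:
- the C-prenylation of free phenols, where O-alkylation and polyalkylation would compete and the aldehyde would react sluggishly;
- the aldol condensation of two unprotected polyphenols, which would need a polyanion and would give a chalcone that cyclises spontaneously to racemic flavanone;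
- the asymmetric ring closure, which would have to pick one of two non-equivalent ortho-hydroxyls (6- versus 8-prenyl) and one enone face, and whose product could racemise by the reverse reaction.

The new route disconnects ring A instead of ring C. The C4a–C5 bond is cut back to a masked tetraketide in which ring C already exists as an enantioenriched 2-aryl-2,3-dihydro-4H-pyran-4-one (O1–C2 being the former aldehyde C=O of a hetero-Diels–Alder reaction) and C8–C7–C6(prenyl)–C5 hangs on C8a as a tert-butyl β-keto ester. Heating releases an acylketene whose carbon C5 closes onto C4a, the nucleophilic end of the enol-ether double bond C4a=C8a that ring A shares with the pyranone; tautomerisation gives the phloroglucinol ring in one operation. The prenyl group sits on the chain carbon that becomes C6, so no phenol is C-prenylated, no 6-/8-regiochemistry arises, and C2 is never formed by a reversible oxa-Michael addition.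

Key step: step 7

Remarks and assumptions:
- Ar denotes 3-(3-methylbut-2-en-1-yl)-4-[(triisopropylsilyl)oxy]phenyl; atom numbers C2–C8a are those of the flavanone.
- The sense of induction in step 4 is assigned by analogy with simple aromatic aldehydes: the ligand enantiomer is to be the one that directs the diene to the Si face of 4, and its antipode would be used if the first run showed the opposite sense.
- Diene 6 is used as the mixture of ketene-acetal isomers formed. Compounds 11, 13 and 14 are mixtures at the ester α-carbon (13 also at the hemiketal carbon) and of keto–enol tautomers; these centres become sp2 in step 7.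

Step 1
Reactants: 1 3-bromo-4-hydroxybenzaldehyde
Product: 2 3-bromo-4-[(triisopropylsilyl)oxy]benzaldehyde
Conditions: iPr3SiCl (1.2 equiv), imidazole (2.5 equiv), DMF, 0 °C → rt, 3 h
Reagents that add atoms: chlorotriisopropylsilane, CC(C)[Si](Cl)(C(C)C)C(C)C
Why: Silylation of the phenol (substitution at silicon by the imidazole-activated chloride) masks the acidic OH for the organometallic and Lewis-acid steps, the bulky triisopropylsilyl group being chosen because a para-formyl aryl silyl ether is otherwise easily cleaved; no stereocentre.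

Step 2
Reactants: 2 3-bromo-4-[(triisopropylsilyl)oxy]benzaldehyde; 3 tributyl(3-methylbut-2-en-1-yl)stannane
Product: 4 3-(3-methylbut-2-en-1-yl)-4-[(triisopropylsilyl)oxy]benzaldehyde
Conditions: 3 (1.3 equiv), Pd(PPh3)4 (5 mol %), DMF, 95 °C, 12 h, Ar; chromatography on K2CO3-doped silica
Reagents that add atoms: none
Why: Stille cross-coupling, in which zerovalent palladium inserts into the C–Br bond, the allylic stannane transmetallates and the η3-prenyl palladium intermediate reductively eliminates at its unsubstituted terminus, should give the linear C-prenyl arene under neutral conditions that leave the aldehyde and the silyl ether untouched; no stereocentre.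

Step 3
Reactants: 5 methyl (E)-3-methoxybut-2-enoate
Product: 6 1,3-dimethoxy-1-[(trimethylsilyl)oxy]buta-1,3-diene
Conditions: LiN(iPr)2 (1.1 equiv), THF, −78 °C, 1 h; Me3SiCl (1.3 equiv), −78 °C → rt; pentane, filtration, distillation
Reagents that add atoms: chlorotrimethylsilane, C[Si](C)(C)Cl
Why: γ-Deprotonation of the vinylogous carbonate to its lithium dienolate and O-silylation (silyl ketene acetal formation) should give the electron-rich 1,1,3-trioxygenated diene; no stereocentre.

Step 4
Reactants: 4 3-(3-methylbut-2-en-1-yl)-4-[(triisopropylsilyl)oxy]benzaldehyde; 6 1,3-dimethoxy-1-[(trimethylsilyl)oxy]buta-1,3-diene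
Product: 8 (6S)-6-Ar-4-methoxy-5,6-dihydro-2H-pyran-2-one, via silyl aldol adduct 7 (not isolated)
Conditions: 6 (1.5 equiv), Ti(OiPr)4 (10 mol %), (S)-2-[(3,5-di-tert-butyl-2-hydroxybenzylidene)amino]-3,3-dimethylbutan-1-ol (11 mol %), 4 Å MS, toluene, −20 °C, 48 h; then CF3CO2H (2 equiv), CH2Cl2, 0 °C, 1 h
Reagents that add atoms: none
Why: Catalytic asymmetric hetero-Diels–Alder reaction, which on the chiral tetravalent titanium Schiff-base complex runs as a Mukaiyama aldol addition of the diene terminus to the Si face of the bound aldehyde (this sets the carbinol carbon, the later C2 and only stereocentre of the target, as S, with O1–C2 being the former C=O bond), followed by acid-induced desilylation and lactonisation onto the cis-disposed ester.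

Step 5
Reactants: 9 tert-butyl acetoacetate; 10 prenyl bromide (1-bromo-3-methylbut-2-ene)
Product: 11 tert-butyl 2-acetyl-5-methylhex-4-enoate
Conditions: NaH (1.0 equiv), THF, 0 °C; 10 (0.9 equiv), 0 °C → rt, 6 h
Reagents that add atoms: none
Why: Acetoacetic ester alkylation (SN2 attack of the sodium enolate on the primary allylic bromide) puts the prenyl group on the carbon that becomes C6 of ring A, a slight deficit of bromide limiting dialkylation; the new centre is racemic and is erased in step 7.

Step 6
Reactants: 11 tert-butyl 2-acetyl-5-methylhex-4-enoate; 8 (6S)-6-Ar-4-methoxy-5,6-dihydro-2H-pyran-2-one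
Product: 14 tert-butyl 2-{[(2S)-2-Ar-4-oxo-3,4-dihydro-2H-pyran-6-yl]acetyl}-5-methylhex-4-enoate, via dilithium dianion 12 (not isolated), via hemiketal adduct 13 (not isolated)
Conditions: 11 (2.6 equiv), LiN(iPr)2 (5.0 equiv), THF, −78 → 0 °C, 30 min; 8 (1.0 equiv), −78 → −30 °C, 2 h; then 0.5 M aq HCl–THF, 0 °C → rt, 1 h
Reagents that add atoms: water, O
Why: The γ-carbanion of the β-keto ester dianion adds 1,2 to the lactone carbonyl (the only carbonyl of 8, the excess dianion deprotonating the adduct against a second addition), and dilute acid then ionises hemiketal 13, a vinylogous ortho ester, water attacks C4 and methanol is lost (Stork–Danheiser-type carbonyl transposition) to give the dihydropyranone with its side chain on C8a; the C2–O1 bond is never broken, so the S configuration is kept.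

Step 7
Reactants: 14 tert-butyl 2-{[(2S)-2-Ar-4-oxo-3,4-dihydro-2H-pyran-6-yl]acetyl}-5-methylhex-4-enoate
Product: 17 (2S)-2-Ar-5,7-dihydroxy-6-(3-methylbut-2-en-1-yl)-2,3-dihydro-4H-chromen-4-one, via acylketene 15 (not isolated), via dienone 16 (not isolated)
Conditions: degassed xylene (0.01 M), 135 °C, slow Ar sweep to carry off tert-butanol, 2–6 h, dark
Reagents that add atoms: none
Why: Proposed new method: on heating, the enol of the tert-butyl β-keto ester loses tert-butanol through a six-membered transition state (the way tert-butyl acetoacetates and dioxinones are known to give acylketenes) to form the α-prenyl acylketene 15, whose C7 carbonyl enolises towards the doubly activated C8 methylene so that C5=C6, C7=C8 and C8a=C4a make up a 3-hydroxy-dienylketene. This closes the C5–C4a bond by thermal 6π-electrocyclisation (seen stepwise, a 6-exo-dig attack of the nucleophilic α-carbon C4a of the vinylogous ester on the ketene carbon) to give the carbocyclic dienone 16, which tautomerises irreversibly to the 5,7-dihydroxy-6-prenyl ring A, the only ring formed and a six-membered one. The closest known reaction types are the electrocyclisation of 3-oxy-dienylketenes to resorcinols in the Danheiser benzannulation and the base-mediated Claisen cyclisation of 3,5,7-triketo esters to acylphloroglucinols, of which this is a neutral, thermal counterpart. No stereocentre is formed, and C2, set in step 4, should be kept because the medium is neutral and aprotic, so that neither enolisation at C3 nor β-elimination of O1 is promoted. The step needs C- rather than O-acylation and closure at C4a: attack by the carbonyl oxygens or by C8 would require four- or eight-membered rings, the ether oxygen O1 of the vinylogous ester is non-nucleophilic and could add only reversibly, the aldol alternative from C6 cannot aromatise because C6 carries the prenyl group, and high dilution suppresses ketene dimerisation. The 6-prenyl pattern is not a matter of selectivity, since the prenyl group is already bonded to the carbon between C5 and C7.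

Step 8
Reactants: 17 (2S)-2-Ar-5,7-dihydroxy-6-(3-methylbut-2-en-1-yl)-2,3-dihydro-4H-chromen-4-one
Product: 18 (2S)-5,7-dihydroxy-2-[4-hydroxy-3-(3-methylbut-2-en-1-yl)phenyl]-6-(3-methylbut-2-en-1-yl)-2,3-dihydro-4H-chromen-4-one
Conditions: Bu4NF (1.1 equiv), AcOH (1.5 equiv), THF, 0 °C, 30 min; pH 5 buffer work-up
Reagents that add atoms: none
Why: Fluoride-mediated desilylation cleaves the aryl Si–O bond (driven by the strong Si–F bond) while acetic acid buffers the liberated phenoxide, so that the base-sensitive flavanone should not open by retro-oxa-Michael reaction and C2 stays S; the prenyl groups are inert.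

**Compound list**
1 | 3-bromo-4-hydroxybenzaldehyde | O=Cc1ccc(O)c(Br)c1 | starting material
2 | 3-bromo-4-[(triisopropylsilyl)oxy]benzaldehyde | O=Cc1ccc(O[Si](C(C)C)(C(C)C)C(C)C)c(Br)c1 | intermediate
3 | tributyl(3-methylbut-2-en-1-yl)stannane | CCCC[Sn](CCCC)(CCCC)CC=C(C)C | starting material
4 | 3-(3-methylbut-2-en-1-yl)-4-[(triisopropylsilyl)oxy]benzaldehyde | CC(C)=CCc1cc(C=O)ccc1O[Si](C(C)C)(C(C)C)C(C)C | intermediate
5 | methyl (E)-3-methoxybut-2-enoate | CO/C(C)=C/C(=O)OC | starting material
6 | 1,3-dimethoxy-1-[(trimethylsilyl)oxy]buta-1,3-diene (ketene-acetal isomers as formed) | C=C(OC)C=C(OC)O[Si](C)(C)C | intermediate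
7 | methyl (2E,5S)-5-Ar-3-methoxy-5-[(trimethylsilyl)oxy]pent-2-enoate | CC(C)=CCc1cc([C@@H](O[Si](C)(C)C)C/C(OC)=C\C(=O)OC)ccc1O[Si](C(C)C)(C(C)C)C(C)C | intermediate (not isolated)
8 | (6S)-6-Ar-4-methoxy-5,6-dihydro-2H-pyran-2-one | CC(C)=CCc1cc([C@@H]2CC(OC)=CC(=O)O2)ccc1O[Si](C(C)C)(C(C)C)C(C)C | intermediate
9 | tert-butyl acetoacetate | CC(=O)CC(=O)OC(C)(C)C | starting material
10 | prenyl bromide (1-bromo-3-methylbut-2-ene) | CC(C)=CCBr | starting material
11 | tert-butyl 2-acetyl-5-methylhex-4-enoate (racemic) | CC(=O)C(CC=C(C)C)C(=O)OC(C)(C)C | intermediate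
12 | dilithium 1-tert-butoxy-2-(3-methylbut-2-en-1-yl)buta-1,3-diene-1,3-diolate (dianion of 11) | [Li+].[Li+].C=C([O-])C(CC=C(C)C)=C([O-])OC(C)(C)C | intermediate (not isolated)
13 | tert-butyl 2-{[(6S)-6-Ar-2-hydroxy-4-methoxy-5,6-dihydro-2H-pyran-2-yl]acetyl}-5-methylhex-4-enoate | CC(C)=CCc1cc([C@@H]2CC(OC)=CC(O)(CC(=O)C(CC=C(C)C)C(=O)OC(C)(C)C)O2)ccc1O[Si](C(C)C)(C(C)C)C(C)C | intermediate (not isolated)
14 | tert-butyl 2-{[(2S)-2-Ar-4-oxo-3,4-dihydro-2H-pyran-6-yl]acetyl}-5-methylhex-4-enoate | CC(C)=CCc1cc([C@@H]2CC(=O)C=C(CC(=O)C(CC=C(C)C)C(=O)OC(C)(C)C)O2)ccc1O[Si](C(C)C)(C(C)C)C(C)C | intermediate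
15 | (2S)-2-Ar-6-[6-methyl-2-oxo-3-(oxomethylidene)hept-5-en-1-yl]-2,3-dihydro-4H-pyran-4-one (acylketene) | CC(C)=CCc1cc([C@@H]2CC(=O)C=C(CC(=O)C(CC=C(C)C)=C=O)O2)ccc1O[Si](C(C)C)(C(C)C)C(C)C | intermediate (not isolated)
16 | (2S)-2-Ar-7-hydroxy-6-(3-methylbut-2-en-1-yl)-2,3-dihydro-4H-chromene-4,5(4aH)-dione | CC(C)=CCc1cc([C@@H]2CC(=O)C3C(=O)C(CC=C(C)C)=C(O)C=C3O2)ccc1O[Si](C(C)C)(C(C)C)C(C)C | intermediate (not isolated)
17 | (2S)-2-Ar-5,7-dihydroxy-6-(3-methylbut-2-en-1-yl)-2,3-dihydro-4H-chromen-4-one | CC(C)=CCc1cc([C@@H]2CC(=O)c3c(cc(O)c(CC=C(C)C)c3O)O2)ccc1O[Si](C(C)C)(C(C)C)C(C)C | intermediate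
18 | (2S)-5,7-dihydroxy-2-[4-hydroxy-3-(3-methylbut-2-en-1-yl)phenyl]-6-(3-methylbut-2-en-1-yl)-2,3-dihydro-4H-chromen-4-one | CC(C)=CCc1cc([C@@H]2CC(=O)c3c(cc(O)c(CC=C(C)C)c3O)O2)ccc1O | target

Total steps: 8. Longest linear sequence: 6 (steps 1, 2, 4, 6, 7, 8); steps 3 and 5 are one-step branches.

**Steps most likely to fail**

1. Step 7 (Proposed new method). The acylketene could be intercepted intermolecularly (dimerisation, O-acylation of the enolic chain of a second molecule) faster than it closes onto C4a. Long heating could also erode the C2 configuration through enolisation of the pyranone towards C3 and reversible electrocyclic opening of the resulting 2H-pyran. Fallback with known reaction types: setting out from 14, the thermolysis would be run in toluene at 110 °C in the presence of benzenethiol, which intercepts the acylketene as the thioester S-phenyl 2-{[(2S)-2-Ar-4-oxo-3,4-dihydro-2H-pyran-6-yl]acetyl}-5-methylhex-4-enethioate F1. Soft enolisation of F1 (MgBr2·OEt2, iPr2NEt, CH2Cl2, 0 °C, then AcOH) would then bring about the ionic Claisen condensation of C4a onto the thioester and aromatisation, coming back to the route at 17.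

2. Step 6. Proton transfer from the lactone to the strongly basic dianion could outrun carbonyl addition and lead to β-elimination of the carboxylate (ring opening to an achiral dienoic acid), or the dianion could add at C4 with loss of methoxide. Fallback: setting out from 8, the small lithium enolate of tert-butyl acetate (LiN(iPr)2, THF, −78 °C), followed by the same dilute-acid transposition, would give tert-butyl [(2S)-2-Ar-4-oxo-3,4-dihydro-2H-pyran-6-yl]acetate F2. CF3CO2H in CH2Cl2 at 0 °C would free [(2S)-2-Ar-4-oxo-3,4-dihydro-2H-pyran-6-yl]acetic acid F3. In parallel, tert-butyl methyl malonate would be alkylated with 10 (NaH, THF) to tert-butyl methyl (3-methylbut-2-en-1-yl)malonate F4 and saponified at the methyl ester (LiOH, THF–H2O, 0 °C) to 2-(tert-butoxycarbonyl)-5-methylhex-4-enoic acid F5. Activation of F3 with 1,1'-carbonyldiimidazole to the acyl imidazolide (2S)-2-Ar-6-[2-(1H-imidazol-1-yl)-2-oxoethyl]-2,3-dihydro-4H-pyran-4-one F6 and treatment with F5, MgCl2 and Et3N (magnesium malonate chain extension with decarboxylation) would come back to the route at 14.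

3. Step 4. The electron-rich aldehyde could react too slowly for the catalysed pathway to dominate, so that facial selectivity is poor, or the aldol adduct could lactonise incompletely. Fallback: setting out from 4, a vinylogous Mukaiyama aldol addition of the dioxinone-derived silyl dienolate 2,2-dimethyl-4-methylidene-6-[(trimethylsilyl)oxy]-4H-1,3-dioxine F7 (from 2,2,6-trimethyl-4H-1,3-dioxin-4-one, LiN(iPr)2, Me3SiCl) would be used. With Ti(OiPr)4 and the BINOL enantiomer that directs attack to the Si face, this would give 6-[(2S)-2-Ar-2-hydroxyethyl]-2,2-dimethyl-4H-1,3-dioxin-4-one F8. Heating F8 in toluene at 110 °C would release acetone and let the hydroxyl trap the acylketene as (6S)-6-Ar-dihydro-2H-pyran-2,4(3H)-dione F9. O-methylation of F9 (Me2SO4, K2CO3, acetone) would come back to the route at 8.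

**Further compounds**
F1 | step 7 | S-phenyl 2-{[(2S)-2-Ar-4-oxo-3,4-dihydro-2H-pyran-6-yl]acetyl}-5-methylhex-4-enethioate | CC(C)=CCc1cc([C@@H]2CC(=O)C=C(CC(=O)C(CC=C(C)C)C(=O)Sc3ccccc3)O2)ccc1O[Si](C(C)C)(C(C)C)C(C)C
F2 | step 6 | tert-butyl [(2S)-2-Ar-4-oxo-3,4-dihydro-2H-pyran-6-yl]acetate | CC(C)=CCc1cc([C@@H]2CC(=O)C=C(CC(=O)OC(C)(C)C)O2)ccc1O[Si](C(C)C)(C(C)C)C(C)C
F3 | step 6 | [(2S)-2-Ar-4-oxo-3,4-dihydro-2H-pyran-6-yl]acetic acid | CC(C)=CCc1cc([C@@H]2CC(=O)C=C(CC(=O)O)O2)ccc1O[Si](C(C)C)(C(C)C)C(C)C
F4 | step 6 | tert-butyl methyl (3-methylbut-2-en-1-yl)malonate | COC(=O)C(CC=C(C)C)C(=O)OC(C)(C)C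
F5 | step 6 | 2-(tert-butoxycarbonyl)-5-methylhex-4-enoic acid | CC(C)=CCC(C(=O)O)C(=O)OC(C)(C)C
F6 | step 6 | (2S)-2-Ar-6-[2-(1H-imidazol-1-yl)-2-oxoethyl]-2,3-dihydro-4H-pyran-4-one | CC(C)=CCc1cc([C@@H]2CC(=O)C=C(CC(=O)n3ccnc3)O2)ccc1O[Si](C(C)C)(C(C)C)C(C)C
F7 | step 4 | 2,2-dimethyl-4-methylidene-6-[(trimethylsilyl)oxy]-4H-1,3-dioxine | C=C1C=C(O[Si](C)(C)C)OC(C)(C)O1
F8 | step 4 | 6-[(2S)-2-Ar-2-hydroxyethyl]-2,2-dimethyl-4H-1,3-dioxin-4-one | CC(C)=CCc1cc([C@@H](O)CC2=CC(=O)OC(C)(C)O2)ccc1O[Si](C(C)C)(C(C)C)C(C)C
F9 | step 4 | (6S)-6-Ar-dihydro-2H-pyran-2,4(3H)-dione | CC(C)=CCc1cc([C@@H]2CC(=O)CC(=O)O2)ccc1O[Si](C(C)C)(C(C)C)C(C)C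
A1 | direct plan | 1-[2,4,6-trihydroxy-3-(3-methylbut-2-en-1-yl)phenyl]ethan-1-one | CC(=O)c1c(O)cc(O)c(CC=C(C)C)c1O
A2 | direct plan | 4-hydroxy-3-(3-methylbut-2-en-1-yl)benzaldehyde | O=Cc1ccc(O)c(CC=C(C)C)c1
A3 | direct plan | (E)-3-[4-hydroxy-3-(3-methylbut-2-en-1-yl)phenyl]-1-[2,4,6-trihydroxy-3-(3-methylbut-2-en-1-yl)phenyl]prop-2-en-1-one | CC(C)=CCc1cc(/C=C/C(=O)c2c(O)cc(O)c(CC=C(C)C)c2O)ccc1O
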